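Readings and results come from a simulation for an exercise.

**Slow loss.** Slowness is what the two earlier runs share. From 0.667 h on, E falls in the larch run at 0.544 h⁻¹, and from 0.500 h on in the alder run at 0.538 h⁻¹, though [G] differs 3.39-fold. So I read this slow loss, with a half-life of 1.27 h in the larch run, as independent of [G].

| flask | E | G | remark | time |
|---|---|---|---|---|
| larch | 3 M | 0.059 M | run made earlier |  |
| alder | 3 M | 0.20 M | run made earlier |  |
| Tuesday's | 3.0 M | 0.0800 M |  | 4.0 h |
| Wednesday's | 3.0 M | 0.150 M |  | 4.0 h |
| Thursday's | 3.0 M | 0.300 M |  | 4.0 h |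

| run | time / h | D / % | E / % |
|---|---|---|---|
| larch | 0.250 | 10.8 | 83.9 |
| larch | 0.333 | 14.9 | 79.6 |
| larch | 0.667 | 25.9 | 65.4 |
| larch | 1.00 | 37.5 | 52.9 |
| larch | 1.50 | 48.6 | 42.9 |
| larch | 3.00 | 69.8 | 18.4 |
| alder | 0.200 | 9.8 | 81.6 |
| alder | 0.500 | 21.5 | 68.3 |
| alder | 1.00 | 34.5 | 52.4 |
| alder | 1.50 | 47.3 | 39.6 |
| alder | 2.00 | 54.3 | 30.7 |
| alder | 3.00 | 66.9 | 17.8 |

(scatter of a reading: 1 percentage point)

- "hardly changes" means that all values lie within two and a half points (for a concentration: within two and a half percent of the largest)

1. amount of D at the end, in percent of the E charged for Tuesday's, Wednesday's, Thursday's, in this order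
2. how the row runs (falls all the way / hardly changes / rises all the way / falls, then rises / rises, then falls)

**First fork.** I follow one molecule of E. My guess is that G, the limiting reagent of this fork, ties up one E per G early on. The toll is then [G]/[E] at the charge, the share of the E charged that G takes: 2.67% in Tuesday's flask. The larch toll is 1.97% and the alder toll 6.67%. I test this on the keep, which is D divided by what escapes the toll. At 3.00 h the larch run gives 71.2% and the alder run 71.7%, a gap of 0.50 percentage points against a scatter of 1 point.

**Tuesday's end.** Tuesday's flask is the near neighbour of the larch run, with [G] at 0.0800 M against 0.059 M. In the larch readings, D gains 86.5% of the E lost between 1.50 h and 3.00 h. I carry the larch keep forward at that share and at the slow rate, and it reaches 78.0% at 4.0 h. I hold the keep equal in the flasks of the row, so in my reckoning the row follows the toll: I expect 75.9%, 74.1% and 70.2%. At equal time, Tuesday's flask should stand 0.55 points below the larch run, a gap to set against that scatter.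

**The result.** The forecast gives 75.7%, 73.8% and 69.9%, a row that falls all the way, 0.20 points below mine for Tuesday's flask, on the ground that “G rapidly ties up roughly one equivalent of E”. The flask gives 76.8%, 75.1% and 71.5%, a row that falls all the way.

    2 E ⇌ Z (K = 0.390 L mol⁻¹, k = 0.0220 L mol⁻¹ h⁻¹)
    E + G → J (k = 12.0 L mol⁻¹ h⁻¹)
    E → D (k = 0.500 h⁻¹)

**Two clocks.** In Tuesday's flask, half of the turnover up to 4.0 h from E and G to J is done by 1.17 min, while half of that from E to D takes 1.07 h, a time 54.9 times as long. At 4.00 h, Tuesday's flask holds G at 0% of its charge and J at 2.67% against a toll of 2.67%, and Thursday's flask holds G at 0% and J at 10.0% against a toll of 10.0%, with a keep of 79.4%.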